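**Plan**

- The target is a (3R)-isoflavanone. In ring C (O1–C2–C3–C4–C4a–C8a) C2 is a bare O–CH2 next to the only stereocenter C3, which carries ring B (2,2-dimethylchroman-6-yl) and the C4 ketone. C2 can therefore begin as the carbon of a methoxy group on C8a, and C3 as an aryl(aroyl)carbene that inserts into one of its C–H bonds.
- Retrosynthetic cuts, in order: the O7–Si bond, the C2–C3 bond (ring C opens to OCH3 plus a diazo group at C3), the C3=N2 unit, the C3–aryl bond to ring B, then O–CH3, O–Si and the C8–prenyl bond, ending at 2',4'-dihydroxyacetophenone.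
- Forward: ring A is decorated first (C-prenylation, O4-silylation, O2-methylation). The purchased bromochroman, with ring B and its pyran ring intact, is joined to the acetyl carbon by Pd-catalysed α-arylation. Diazo transfer follows, ring C closes last, and the silyl group is removed.
- Stereochemistry: C3 is set during the ring closure by the chiral dirhodium tetracarboxylate Rh2(S-PTAD)4. It is preserved by base-free handling and a buffered desilylation.

Key step: step 6

Assumption: 6-bromo-2,2-dimethylchroman is taken as a purchasable building block, and Rh2(S-PTAD)4 is assumed to give the (3R) product; if the sense of induction proves opposite, the mirror-image catalyst Rh2(R-PTAD)4 is used with nothing else changed.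

A triisopropylsilyl ether is used at O7 in place of a tert-butyldimethylsilyl ether, because a silyl ether para to the ketone must survive carbonate, tert-butoxide and DBU before it is removed.

**Step 1**
Reactants: 1 2',4'-dihydroxyacetophenone; 2 prenyl bromide
Product: 3 1-[2,4-dihydroxy-3-(3-methylbut-2-en-1-yl)phenyl]ethanone
Conditions: KOH (10% aq.), 0 °C to rt; chromatographic separation from the C5 and O-alkylated isomers
Reagents that add atoms: none
Why: In water the resorcinol-type phenoxide of 1 is alkylated on carbon at C3, the position activated by both oxygens (C-prenylation of a phenolate), a known though unselective reaction from which 3 is isolated by chromatography.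

**Step 2**
Reactants: 3 1-[2,4-dihydroxy-3-(3-methylbut-2-en-1-yl)phenyl]ethanone
Product: 4 1-[2-hydroxy-3-(3-methylbut-2-en-1-yl)-4-(triisopropylsilyloxy)phenyl]ethanone
Conditions: iPr3SiCl, imidazole, DMF, 0 °C to rt
Reagents that add atoms: chlorotriisopropylsilane, CC(C)[Si](Cl)(C(C)C)C(C)C
Why: The 2-OH is tied up in a hydrogen bond to the acetyl group, so imidazole-mediated silylation with the bulky chlorosilane should take only the free 4-OH.

**Step 3**
Reactants: 4 1-[2-hydroxy-3-(3-methylbut-2-en-1-yl)-4-(triisopropylsilyloxy)phenyl]ethanone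
Product: 5 1-[2-methoxy-3-(3-methylbut-2-en-1-yl)-4-(triisopropylsilyloxy)phenyl]ethanone
Conditions: MeI (excess), K2CO3 (anhydrous), acetone, 45 °C
Reagents that add atoms: iodomethane, CI
Why: Williamson etherification of the chelated phenol under anhydrous carbonate conditions, which should leave the hindered silyl ether and the ketone alone, installs the methyl group whose carbon later becomes C2.

**Step 4**
Reactants: 5 1-[2-methoxy-3-(3-methylbut-2-en-1-yl)-4-(triisopropylsilyloxy)phenyl]ethanone; 6 6-bromo-2,2-dimethylchroman
Product: 7 2-(2,2-dimethylchroman-6-yl)-1-[2-methoxy-3-(3-methylbut-2-en-1-yl)-4-(triisopropylsilyloxy)phenyl]ethanone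
Conditions: Pd(OAc)2 (2 mol %), XPhos (4 mol %), NaOtBu (2.2 equiv), toluene, 60 °C
Reagents that add atoms: none
Why: In this Buchwald–Hartwig-type ketone α-arylation, zerovalent palladium formed from Pd(OAc)2 and the bulky biaryl phosphine inserts into the C–Br bond of 6, the sodium enolate of the methyl ketone replaces bromide, and reductive elimination forms the C3–aryl bond, with the bulky ligand and the hindered product enolate expected to stop the reaction at monoarylation.

**Step 5**
Reactants: 7 2-(2,2-dimethylchroman-6-yl)-1-[2-methoxy-3-(3-methylbut-2-en-1-yl)-4-(triisopropylsilyloxy)phenyl]ethanone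
Product: 8 2-diazo-2-(2,2-dimethylchroman-6-yl)-1-[2-methoxy-3-(3-methylbut-2-en-1-yl)-4-(triisopropylsilyloxy)phenyl]ethanone
Conditions: 4-acetamidobenzenesulfonyl azide, DBU, MeCN, 0 °C to rt; rapid filtration through silica, stored cold
Reagents that add atoms: 4-acetamidobenzenesulfonyl azide, CC(=O)Nc1ccc(cc1)S(=O)(=O)N=[N+]=[N-]
Why: Regitz diazo transfer: DBU deprotonates the CH2 group, which is acidified by both the ketone and the aryl ring, and the enolate takes the two terminal nitrogens of the sulfonyl azide with release of the sulfonamide.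

**Step 6**
Reactants: 8 2-diazo-2-(2,2-dimethylchroman-6-yl)-1-[2-methoxy-3-(3-methylbut-2-en-1-yl)-4-(triisopropylsilyloxy)phenyl]ethanone
Product: 9 (3R)-3-(2,2-dimethylchroman-6-yl)-8-(3-methylbut-2-en-1-yl)-7-(triisopropylsilyloxy)chroman-4-one
Conditions: Rh2(S-PTAD)4 (dirhodium tetrakis[(S)-(1-adamantyl)(N-phthalimido)acetate], 1 mol %), 2,2-dimethylbutane, 50 °C, slow addition of 8 under argon; neutral silica
Reagents that add atoms: none
Why: Proposed new method: the diazoketone loses N2 on the divalent rhodium paddlewheel to give an electrophilic rhodium carbene at C3, stabilised by the chroman aryl ring as donor and the aroyl carbonyl as acceptor, which takes a hydridic C–H bond of the neighbouring O-methyl group through a concerted, asynchronous three-centre transition state and forms the C2–C3 bond as the metal departs. The closest known reaction types are the chiral dirhodium carboxylate catalysed C–H insertion of 2-alkoxyaryl diazoketones into secondary O–CH2R sites to give chroman-4-ones and the intermolecular insertion of aryl-substituted donor/acceptor carbenes into methyl ethers; combining them on a primary O–CH3 site with an aryl ketone carbene is the untested part. Ring C closes by a 1,6-insertion to a six-membered ring, because the atom at the usual 1,5-position is O1 and carries no hydrogen. The new stereocenter is the carbene carbon C3, and its configuration is decided by which face of the planar carbene the C–H bond reaches inside the chiral pocket of the four phthalimido-adamantylacetate ligands, while C2 ends as a non-stereogenic CH2. The step needs insertion to win over attack of the O1 lone pair, which gives a five-membered oxonium ylide, and over intermolecular reaction with the prenyl alkene: the ylide can only go forward by a slow methyl 1,2-shift and otherwise reverts, the methoxy group flanked by two ortho substituents is pushed out of the ring plane toward the side chain, the prenyl group sits meta to that side chain and cannot reach the carbene, and slow addition keeps the carbene concentration low. The product is kept away from base so that the acidic C3–H is not exchanged.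

**Step 7**
Reactants: 9 (3R)-3-(2,2-dimethylchroman-6-yl)-8-(3-methylbut-2-en-1-yl)-7-(triisopropylsilyloxy)chroman-4-one
Product: 10 (3R)-3-(2,2-dimethylchroman-6-yl)-7-hydroxy-8-(3-methylbut-2-en-1-yl)chroman-4-one
Conditions: Bu4NF (1.1 equiv), AcOH (1.5 equiv), THF, 0 °C
Reagents that add atoms: none
Why: Fluoride-mediated desilylation of the electron-poor aryl silyl ether (para to the ketone) is fast, and acetic acid protonates the phenoxide at once, so the medium should never become basic enough to enolise C3, while the prenyl group and the chroman ether are inert.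

**Compound list**

1 | 2',4'-dihydroxyacetophenone | CC(=O)c1ccc(O)cc1O | starting material
2 | prenyl bromide (1-bromo-3-methylbut-2-ene) | CC(C)=CCBr | starting material
3 | 1-[2,4-dihydroxy-3-(3-methylbut-2-en-1-yl)phenyl]ethanone | CC(=O)c1ccc(O)c(CC=C(C)C)c1O | intermediate
4 | 1-[2-hydroxy-3-(3-methylbut-2-en-1-yl)-4-(triisopropylsilyloxy)phenyl]ethanone | CC(=O)c1ccc(O[Si](C(C)C)(C(C)C)C(C)C)c(CC=C(C)C)c1O | intermediate
5 | 1-[2-methoxy-3-(3-methylbut-2-en-1-yl)-4-(triisopropylsilyloxy)phenyl]ethanone | CC(=O)c1ccc(O[Si](C(C)C)(C(C)C)C(C)C)c(CC=C(C)C)c1OC | intermediate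
6 | 6-bromo-2,2-dimethylchroman | CC1(C)CCc2cc(Br)ccc2O1 | starting material
7 | 2-(2,2-dimethylchroman-6-yl)-1-[2-methoxy-3-(3-methylbut-2-en-1-yl)-4-(triisopropylsilyloxy)phenyl]ethanone | CC(C)=CCc1c(O[Si](C(C)C)(C(C)C)C(C)C)ccc(C(=O)Cc2ccc3c(c2)CCC(C)(C)O3)c1OC | intermediate
8 | 2-diazo-2-(2,2-dimethylchroman-6-yl)-1-[2-methoxy-3-(3-methylbut-2-en-1-yl)-4-(triisopropylsilyloxy)phenyl]ethanone | CC(C)=CCc1c(O[Si](C(C)C)(C(C)C)C(C)C)ccc(C(=O)C(=[N+]=[N-])c2ccc3c(c2)CCC(C)(C)O3)c1OC | intermediate
9 | (3R)-3-(2,2-dimethylchroman-6-yl)-8-(3-methylbut-2-en-1-yl)-7-(triisopropylsilyloxy)chroman-4-one | CC(C)=CCc1c(O[Si](C(C)C)(C(C)C)C(C)C)ccc2c1OC[C@@H](c1ccc3c(c1)CCC(C)(C)O3)C2=O | intermediate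
10 | (3R)-3-(2,2-dimethylchroman-6-yl)-7-hydroxy-8-(3-methylbut-2-en-1-yl)chroman-4-one | CC(C)=CCc1c(O)ccc2c1OC[C@@H](c1ccc3c(c1)CCC(C)(C)O3)C2=O | target

**Step count**

Total: 7 steps. Longest linear sequence: 7 steps (1 to 10); 2 and 6 are bought.

**Steps most likely to fail**

1. Step 6. The carbene may be drained into the five-membered oxonium ylide at O1 and on to a methyl 1,2-shift, or the insertion may proceed with poor facial discrimination at C3. The fallback sets out from 7 and returns at 9, using known reaction types only.
   - Chelation-assisted cleavage of the methyl ether ortho to the ketone with MgI2·OEt2 in toluene at 80 °C should give 2-(2,2-dimethylchroman-6-yl)-1-[2-hydroxy-3-(3-methylbut-2-en-1-yl)-4-(triisopropylsilyloxy)phenyl]ethanone F1.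
   - Heating F1 with N,N-dimethylformamide dimethyl acetal in toluene at 90 °C supplies C2 and closes ring C to the isoflavone 3-(2,2-dimethylchroman-6-yl)-8-(3-methylbut-2-en-1-yl)-7-(triisopropylsilyloxy)chromen-4-one F2.
   - Asymmetric transfer hydrogenation with RuCl(p-cymene)[(R,R)-TsDPEN] in HCO2H/Et3N at 40 °C first reduces the C2=C3 bond to the racemic isoflavanone F3, which is not isolated and racemises under the amine.
   - The same catalyst then reduces F3 under dynamic kinetic resolution to the cis alcohol (3R,4R)-3-(2,2-dimethylchroman-6-yl)-8-(3-methylbut-2-en-1-yl)-7-(triisopropylsilyloxy)chroman-4-ol F4. The usual aryl ketone model predicts 4R for the (R,R) ligand, and the cis preference then fixes 3R.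
   - Oxidation of C4 with Dess–Martin periodinane and NaHCO3 in CH2Cl2 at 0 °C returns the ketone without touching C3 and gives 9.

2. Step 1. Alkylation may go to O4 or C5, or a second prenyl group may be introduced, leaving little of the C3 isomer. The fallback sets out from 1 and returns at 3.
   - Etherification of the free 4-OH with 3-chloro-3-methylbut-1-yne (K2CO3, KI, CuI cat., acetone, reflux) should give 1-[2-hydroxy-4-(2-methylbut-3-yn-2-yloxy)phenyl]ethanone F5.
   - Semi-hydrogenation (H2, Pd/CaCO3 poisoned with Pb(OAc)2, quinoline, EtOAc) gives the 1,1-dimethylallyl ether 1-[2-hydroxy-4-(2-methylbut-3-en-2-yloxy)phenyl]ethanone F6.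
   - Aromatic Claisen rearrangement in N,N-diethylaniline at 130 °C moves the allyl unit with inversion to C3, the position favoured by the chelated 2-hydroxyacetyl unit, and delivers 3.

3. Step 4. The silyl ether may be lost or a second aryl group introduced under tert-butoxide, or the hindered enolate may couple sluggishly. The fallback sets out from 5 and returns at 7.
   - Me3SiOTf and Et3N in CH2Cl2 at 0 °C convert the ketone into the enol silane trimethyl({1-[2-methoxy-3-(3-methylbut-2-en-1-yl)-4-(triisopropylsilyloxy)phenyl]ethenyl}oxy)silane F7.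
   - F7 is coupled with 6 under neutral conditions (Bu3SnF, PdCl2[P(o-tolyl)3]2 cat., toluene, 100 °C) through a tin enolate formed in the flask. This fluoride-promoted Pd arylation of methyl ketone enol silanes is inherently monoselective and needs no alkoxide base.

**Further compounds**

F1 | step 6 | 2-(2,2-dimethylchroman-6-yl)-1-[2-hydroxy-3-(3-methylbut-2-en-1-yl)-4-(triisopropylsilyloxy)phenyl]ethanone | CC(C)=CCc1c(O[Si](C(C)C)(C(C)C)C(C)C)ccc(C(=O)Cc2ccc3c(c2)CCC(C)(C)O3)c1O
F2 | step 6 | 3-(2,2-dimethylchroman-6-yl)-8-(3-methylbut-2-en-1-yl)-7-(triisopropylsilyloxy)chromen-4-one | CC(C)=CCc1c(O[Si](C(C)C)(C(C)C)C(C)C)ccc2c1OC=C(c1ccc3c(c1)CCC(C)(C)O3)C2=O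
F3 | step 6 | racemic 3-(2,2-dimethylchroman-6-yl)-8-(3-methylbut-2-en-1-yl)-7-(triisopropylsilyloxy)chroman-4-one | CC(C)=CCc1c(O[Si](C(C)C)(C(C)C)C(C)C)ccc2c1OCC(c1ccc3c(c1)CCC(C)(C)O3)C2=O
F4 | step 6 | (3R,4R)-3-(2,2-dimethylchroman-6-yl)-8-(3-methylbut-2-en-1-yl)-7-(triisopropylsilyloxy)chroman-4-ol | CC(C)=CCc1c(O[Si](C(C)C)(C(C)C)C(C)C)ccc2c1OC[C@@H](c1ccc3c(c1)CCC(C)(C)O3)[C@H]2O
F5 | step 1 | 1-[2-hydroxy-4-(2-methylbut-3-yn-2-yloxy)phenyl]ethanone | CC(=O)c1ccc(OC(C)(C)C#C)cc1O
F6 | step 1 | 1-[2-hydroxy-4-(2-methylbut-3-en-2-yloxy)phenyl]ethanone | CC(=O)c1ccc(OC(C)(C)C=C)cc1O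
F7 | step 4 | trimethyl({1-[2-methoxy-3-(3-methylbut-2-en-1-yl)-4-(triisopropylsilyloxy)phenyl]ethenyl}oxy)silane | C=C(O[Si](C)(C)C)c1ccc(O[Si](C(C)C)(C(C)C)C(C)C)c(CC=C(C)C)c1OC
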